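Ring B of the 1-aryl-1,2-dihydronaphthalene is opened at C4–C4a and C1–C2. This leaves a benzylic C4a–C8a–C1 unit and a C4–C3–C2 unit that is itaconic acid. The key step exploits two features. C1 is para-benzylic to the free 4-OH of pendant guaiacyl ring C, so it can be unmasked as a p-quinone methide carbon, and C4a can carry the bromine of 6-bromoisovanillin. In one operation palladium arylates the CH2 terminus of di-tert-butyl itaconate, and the new C2 carbanion, paired with a chiral ammonium ion, closes onto C1. The precursor is an acyclic aryl bromide/diarylmethyl sulfone already bearing the (Z)-enol ether arm. C2 is finally set cis by kinetic protonation.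

Key step: step 7

Locants: dihydronaphthalene numbering is used, with C1 (CH–aryl), C2 (CH–CO2H), C3, C4 (=CH), C4a, C5–C8, C8a. Ring A is the benzo ring, ring B the dihydro ring, ring C the aryl group on C1, and ring D the aryl group of the enol ether arm. The target SMILES reads as the 1,2-cis (1R,2R) isomer with a (Z)-enol ether.

Assumption: silyl ether 2 and MOM ether 9 are taken as catalogue compounds; each is otherwise one routine protection away from 4-bromoguaiacol or vanillin.

Step 1
Reactants: 1 2-bromo-5-hydroxy-4-methoxybenzaldehyde (6-bromoisovanillin); 2 (4-bromo-2-methoxyphenoxy)(tert-butyl)dimethylsilane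
Product: 4 racemic carbinol 4-bromo-5-{[4-(tert-butyldimethylsilyloxy)-3-methoxyphenyl](hydroxy)methyl}-2-methoxyphenol, via arylmagnesium bromide 3 (not isolated)
Conditions: 2, Mg, THF, 45 °C; separately 1, i-PrMgCl (1.0 equiv), THF, −20 °C, then 3 (1.3 equiv), −20 °C to rt; aq NH4Cl
Reagents that add atoms: none
Why: Grignard addition to the aldehyde; the magnesium phenoxide of 1 is inert, the aryl bromide does not exchange with an arylmagnesium halide at this temperature, and the racemic carbinol centre is harmless because C1 is planarised in step 7.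

Step 2
Reactants: 4 racemic carbinol
Product: 5 racemic sulfone 4-bromo-5-{[4-(tert-butyldimethylsilyloxy)-3-methoxyphenyl](4-methylphenylsulfonyl)methyl}-2-methoxyphenol
Conditions: p-TolSO2H (1.3 equiv), CH2Cl2, rt, short reaction time
Reagents that add atoms: 4-methylbenzenesulfinic acid, Cc1ccc(cc1)S(=O)O
Why: SN1-type dehydrative sulfonylation of an electron-rich benzhydrol; only the carbinol ionises, sulfur attack gives the stable sulfone, and the group both masks the carbinol for step 4 and later serves as the leaving group, while the C7 phenol stays free.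

Step 3
Reactants: 6 tert-butyl 2-(diethoxyphosphoryl)acetate
Product: 7 tert-butyl 2-diazo-2-(diethoxyphosphoryl)acetate
Conditions: NaH, THF, 0 °C; 4-acetamidobenzenesulfonyl azide, 0 °C to rt; aq NH4Cl
Reagents that add atoms: 4-acetamidobenzenesulfonyl azide, CC(=O)Nc1ccc(cc1)S(=O)(=O)N=[N+]=[N-]
Why: Regitz diazo transfer onto the doubly activated methylene of a phosphonoacetate.

Step 4
Reactants: 5 racemic sulfone; 7 diazophosphonoacetate
Product: 8 tert-butyl 2-{4-bromo-5-[(4-(tert-butyldimethylsilyloxy)-3-methoxyphenyl)(tosyl)methyl]-2-methoxyphenoxy}-2-(diethoxyphosphoryl)acetate (diastereomer mixture)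
Conditions: Rh2(OAc)4 (2 mol %), toluene, 80 °C, slow addition of 7
Reagents that add atoms: none
Why: rhodium-carbenoid O–H insertion into the only free O–H (the C7 phenol); both stereocentres present are erased later, so the mixture is used as such.

Step 5
Reactants: 8 aryloxyphosphonoacetate; 9 3-methoxy-4-(methoxymethoxy)benzaldehyde
Product: 11 tert-butyl (Z)-2-{4-bromo-5-[(4-hydroxy-3-methoxyphenyl)(tosyl)methyl]-2-methoxyphenoxy}-3-[3-methoxy-4-(methoxymethoxy)phenyl]acrylate, via silyl ether 10 (not isolated)
Conditions: NaH (1.05 equiv), THF, 0 °C; 9, 0 °C to rt; then AcOH (3 equiv), Bu4NF (1.2 equiv), 0 °C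
Reagents that add atoms: none
Why: Horner–Wadsworth–Emmons olefination places ring D trans to the ester, which is the (Z)-α-aryloxyacrylate; acetic-acid-buffered fluoride then frees only the ring C phenol and keeps it protonated, so sulfinate is not yet expelled.

Step 6
Reactants: 12 itaconic acid
Product: 13 di-tert-butyl itaconate
Conditions: 2-methylpropene (excess), H2SO4 (cat.), CH2Cl2, sealed vessel, rt
Reagents that add atoms: 2-methylpropene, CC(C)=C
Why: acid-catalysed addition of both carboxylic acids to isobutene (tert-butyl ester formation) gives esters that can be removed at the end without base.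

Step 7
Reactants: 11 aryl bromide/sulfone/phenol; 13 di-tert-butyl itaconate (2 equiv)
Product: 16 di-tert-butyl (1R,2S)-7-{[(Z)-1-(tert-butoxycarbonyl)-2-[3-methoxy-4-(methoxymethoxy)phenyl]vinyl]oxy}-1-(4-hydroxy-3-methoxyphenyl)-6-methoxy-1,2-dihydronaphthalene-2,3-dicarboxylate, via benzylidenesuccinate 14 (not isolated), via quinone methide 15 (not isolated)
Conditions: Pd(P(t-Bu)3)2 (5 mol %), O-benzyl-N-(9-anthracenylmethyl)dihydrocinchoninium or -dihydrocinchonidinium bromide (10 mol %; the pseudoenantiomer that gives (1R,2S)-16), K2CO3 (powder, 4 equiv), toluene, 35–40 °C, argon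
Reagents that add atoms: none
Why: Proposed new method: this is a domino Mizoroki–Heck arylation/ion-pair-controlled intramolecular 1,6-conjugate addition, a formal (3+3) annulation whose parts are each known (Heck arylation of itaconates at CH2, release of quinone methides from sulfone precursors by inorganic base, phase-transfer-catalysed asymmetric 1,6-addition of carbon acids to p-quinone methides, six-ring closure by enolate 1,6-addition) but have not been merged or run with an ester dienolate. Zerovalent palladium inserts into C4a–Br and carbopalladates the unsubstituted CH2 of 13 (C4–C4a), syn β-hydride elimination gives the (E)-alkene 14 with ring A cis to the C2 methylene, and the ammonium phenoxide of ring C expels sulfinate to give 15. C2–H of 15 is α to an ester and vinylogously benzylic, so the carbonate/ammonium pair removes it and the dienolate closes ring B in a 6-(enolexo)-exo-trig mode onto C1 (equally a disrotatory 6π closure of the phenoxide/vinyl-o-quinodimethane resonance form), driven by rearomatisation of ring C (C1–C2). C1 is set in this closure by the chiral ammonium cation, the only soluble counter-ion of the closing anion in toluene, which distinguishes the two helical folds of the C2–C3–C4–C4a–C8a–C1 array (with the fold chosen by the catalyst pseudoenantiomer), whereas C2 should settle under carbonate as the 1,2-trans epimer and is only provisional, being reset in step 8. Site selectivity (C4a of ring A, not the equally electron-rich ring C) is fixed by the bromine atom, Heck regiochemistry by the 1,1-disubstituted acrylate, and the order of events by acidity and proximity, because 13 is a weaker carbon acid than 15 and could only react intermolecularly.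

Step 8
Reactants: 16 (1R,2S)-trans triester
Product: 18 di-tert-butyl (1R,2R)-7-{[(Z)-1-(tert-butoxycarbonyl)-2-[3-methoxy-4-(methoxymethoxy)phenyl]vinyl]oxy}-1-(4-hydroxy-3-methoxyphenyl)-6-methoxy-1,2-dihydronaphthalene-2,3-dicarboxylate, via dilithium dienolate 17 (not isolated)
Conditions: LiN(i-Pr)2 (2.4 equiv), THF, −78 °C, argon; then t-BuCO2H (6 equiv) in THF, −78 °C, then warm
Reagents that add atoms: none
Why: contra-thermodynamic kinetic protonation of an ester dienolate; deprotonation of the phenol and then C2–H flattens C2 into 17, whose C1 aryl group stands pseudo-axial on the nearly planar ring B and screens one face, so the bulky acid protonates the α-carbon C2 (the kinetic site, which keeps C3=C4 conjugated) anti to ring C and leaves the C2 ester cis to it (2R), with C1 untouched.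

Step 9
Reactants: 18 (1R,2R)-cis triester
Product: 19 (1R,2R)-7-{[(Z)-1-carboxy-2-(4-hydroxy-3-methoxyphenyl)vinyl]oxy}-1-(4-hydroxy-3-methoxyphenyl)-6-methoxy-1,2-dihydronaphthalene-2,3-dicarboxylic acid (target)
Conditions: CF3CO2H/CH2Cl2/H2O (45:50:5), 0 °C to rt
Reagents that add atoms: none
Why: acidolysis (loss of isobutene from three tert-butyl esters, hydrolysis of the MOM acetal) needs no base, so the epimerisable C2–H, the (Z)-α-aryloxyacrylate and C3=C4 should survive.

Compound list
1 | 2-bromo-5-hydroxy-4-methoxybenzaldehyde | O=Cc1cc(O)c(OC)cc1Br | starting material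
2 | (4-bromo-2-methoxyphenoxy)(tert-butyl)dimethylsilane | COc1cc(Br)ccc1O[Si](C)(C)C(C)(C)C | starting material
3 | [4-(tert-butyldimethylsilyloxy)-3-methoxyphenyl]magnesium bromide | COc1cc([Mg]Br)ccc1O[Si](C)(C)C(C)(C)C | intermediate
4 | racemic diaryl carbinol with free C7 phenol | COc1cc(Br)c(cc1O)C(O)c1ccc(O[Si](C)(C)C(C)(C)C)c(OC)c1 | intermediate
5 | racemic diarylmethyl p-tolyl sulfone with free C7 phenol | COc1cc(Br)c(cc1O)C(c1ccc(O[Si](C)(C)C(C)(C)C)c(OC)c1)S(=O)(=O)c1ccc(C)cc1 | intermediate
6 | tert-butyl 2-(diethoxyphosphoryl)acetate | CCOP(=O)(CC(=O)OC(C)(C)C)OCC | starting material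
7 | tert-butyl 2-diazo-2-(diethoxyphosphoryl)acetate | CCOP(=O)(OCC)C(=[N+]=[N-])C(=O)OC(C)(C)C | intermediate
8 | α-aryloxyphosphonoacetate (diastereomer mixture) | COc1cc(Br)c(cc1OC(C(=O)OC(C)(C)C)P(=O)(OCC)OCC)C(c1ccc(O[Si](C)(C)C(C)(C)C)c(OC)c1)S(=O)(=O)c1ccc(C)cc1 | intermediate
9 | 3-methoxy-4-(methoxymethoxy)benzaldehyde | COCOc1ccc(C=O)cc1OC | starting material
10 | (Z)-α-aryloxyacrylate, ring C as silyl ether | COc1cc(/C=C(\Oc2cc(C(c3ccc(O[Si](C)(C)C(C)(C)C)c(OC)c3)S(=O)(=O)c3ccc(C)cc3)c(Br)cc2OC)C(=O)OC(C)(C)C)ccc1OCOC | intermediate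
11 | (Z)-α-aryloxyacrylate, ring C as free phenol (key-step precursor) | COc1cc(/C=C(\Oc2cc(C(c3ccc(O)c(OC)c3)S(=O)(=O)c3ccc(C)cc3)c(Br)cc2OC)C(=O)OC(C)(C)C)ccc1OCOC | intermediate
12 | itaconic acid | C=C(CC(=O)O)C(=O)O | starting material
13 | di-tert-butyl itaconate | C=C(CC(=O)OC(C)(C)C)C(=O)OC(C)(C)C | intermediate
14 | (E)-benzylidenesuccinate (Heck product, sulfone still in place) | COc1cc(/C=C(\Oc2cc(C(c3ccc(O)c(OC)c3)S(=O)(=O)c3ccc(C)cc3)c(/C=C(\CC(=O)OC(C)(C)C)C(=O)OC(C)(C)C)cc2OC)C(=O)OC(C)(C)C)ccc1OCOC | intermediate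
15 | p-quinone methide of 14 (ring C quinoid, C1 sp2) | COc1cc(/C=C(\Oc2cc(C=C3C=CC(=O)C(OC)=C3)c(/C=C(\CC(=O)OC(C)(C)C)C(=O)OC(C)(C)C)cc2OC)C(=O)OC(C)(C)C)ccc1OCOC | intermediate
16 | (1R,2S)-trans-dihydronaphthalene tri-tert-butyl ester | COc1cc(/C=C(\Oc2cc3c(cc2OC)C=C(C(=O)OC(C)(C)C)[C@@H](C(=O)OC(C)(C)C)[C@@H]3c2ccc(O)c(OC)c2)C(=O)OC(C)(C)C)ccc1OCOC | intermediate
17 | dilithium phenoxide/C2 dienolate, C1 configuration retained | COc1cc(/C=C(\Oc2cc3c(cc2OC)C=C(C(=O)OC(C)(C)C)C(=C([O-])OC(C)(C)C)[C@@H]3c2ccc([O-])c(OC)c2)C(=O)OC(C)(C)C)ccc1OCOC.[Li+].[Li+] | intermediate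
18 | (1R,2R)-cis-dihydronaphthalene tri-tert-butyl ester | COc1cc(/C=C(\Oc2cc3c(cc2OC)C=C(C(=O)OC(C)(C)C)[C@H](C(=O)OC(C)(C)C)[C@@H]3c2ccc(O)c(OC)c2)C(=O)OC(C)(C)C)ccc1OCOC | intermediate
19 | CNP0328417.1, (1R,2R)-cis triacid with (Z)-enol ether | COc1cc(/C=C(\Oc2cc3c(cc2OC)C=C(C(=O)O)[C@H](C(=O)O)[C@@H]3c2ccc(O)c(OC)c2)C(=O)O)ccc1O | target

Total step count: 9. Longest linear sequence: 7 steps (1, 2, 4, 5, 7, 8, 9).

Steps most likely to fail

Step 7.
- What may go wrong: the quinone methide may be intercepted before the Heck event by itaconate anion, sulfinate or a second phenoxide. The aryl bromide may be reduced. The ion pair may discriminate the two faces only weakly at the temperature the Heck half needs.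
- Fallback: this route sets out from 10, isolated before desilylation, and returns at 16. It uses only known reaction types, taken one at a time.
  - A classical Heck reaction of 10 with 13 (Pd(OAc)2, P(o-tol)3, Et3N, MeCN, 85 °C) gives the silyl-protected (E)-benzylidenesuccinate F1.
  - Unbuffered Bu4NF followed by DBU (THF, 0 °C) frees the phenoxide, expels sulfinate and closes ring B to the racemic trans triester F2.
  - The ring C phenol of F2 is esterified with (S)-2-methoxy-2-phenylacetic acid (DCC, DMAP). The diastereomers are separated to give the (1R,2S) mandelate F3.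
  - Methanolysis of the aryl ester (K2CO3, MeOH, 0 °C) then delivers 16.

Step 8.
- What may go wrong: the proton may arrive from the shielded face or at C4. C2 may re-equilibrate on warming. The dienolate may be oxidised by air to the naphthalene.
- Fallback: this route sets out from 16 and returns at 18. It moves the stereodefining event from a lithium dienolate to a neutral silyl ketene acetal.
  - LiN(i-Pr)2 and then Me3SiCl (THF, −78 °C) give the bis-silylated ketene acetal F4.
  - F4 is protonated in toluene at −78 °C by a Lewis acid-assisted Brønsted acid, the matched enantiomer of BINOL·SnCl4, whose bulk and chirality can reinforce attack anti to ring C.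
  - Aqueous work-up removes the aryl silyl ether.

Step 5.
- What may go wrong: geometric control in the olefination may be poor, and sulfinate may be lost early under base.
- Fallback: this route sets out from 5 and returns at 10. It replaces steps 3–5 by an aldol/elimination sequence.
  - Alkylation of the C7 phenol with tert-butyl bromoacetate (K2CO3, acetone) gives the aryloxyacetate F5.
  - LiN(i-Pr)2 (2.1 equiv; the first equivalent is taken up by the sulfone C–H) and then 9 at −78 °C give the β-hydroxy ester F6.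
  - MsCl/Et3N gives the mesylate F7.
  - DBU eliminates F7 by an E1cB path to the thermodynamically preferred (Z)-alkene 10.

Further compounds
F1 | step 7 | silyl-protected (E)-benzylidenesuccinate | COc1cc(/C=C(\Oc2cc(C(c3ccc(O[Si](C)(C)C(C)(C)C)c(OC)c3)S(=O)(=O)c3ccc(C)cc3)c(/C=C(\CC(=O)OC(C)(C)C)C(=O)OC(C)(C)C)cc2OC)C(=O)OC(C)(C)C)ccc1OCOC
F2 | step 7 | racemic trans triester (both enantiomers of 16) | COc1cc(/C=C(\Oc2cc3c(cc2OC)C=C(C(=O)OC(C)(C)C)C(C(=O)OC(C)(C)C)C3c2ccc(O)c(OC)c2)C(=O)OC(C)(C)C)ccc1OCOC
F3 | step 7 | (1R,2S) triester, ring C phenol as (S)-2-methoxy-2-phenylacetate | COc1cc(/C=C(\Oc2cc3c(cc2OC)C=C(C(=O)OC(C)(C)C)[C@@H](C(=O)OC(C)(C)C)[C@@H]3c2ccc(OC(=O)[C@@H](OC)c4ccccc4)c(OC)c2)C(=O)OC(C)(C)C)ccc1OCOC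
F4 | step 8 | C2 trimethylsilyl ketene acetal with ring C trimethylsilyl ether | COc1cc(/C=C(\Oc2cc3c(cc2OC)C=C(C(=O)OC(C)(C)C)C(=C(O[Si](C)(C)C)OC(C)(C)C)[C@@H]3c2ccc(O[Si](C)(C)C)c(OC)c2)C(=O)OC(C)(C)C)ccc1OCOC
F5 | step 5 | tert-butyl aryloxyacetate of 5 | COc1cc(Br)c(cc1OCC(=O)OC(C)(C)C)C(c1ccc(O[Si](C)(C)C(C)(C)C)c(OC)c1)S(=O)(=O)c1ccc(C)cc1
F6 | step 5 | β-hydroxy-α-aryloxy ester (diastereomer mixture) | COc1cc(Br)c(cc1OC(C(O)c1ccc(OCOC)c(OC)c1)C(=O)OC(C)(C)C)C(c1ccc(O[Si](C)(C)C(C)(C)C)c(OC)c1)S(=O)(=O)c1ccc(C)cc1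
F7 | step 5 | mesylate of F6 | COc1cc(Br)c(cc1OC(C(OS(C)(=O)=O)c1ccc(OCOC)c(OC)c1)C(=O)OC(C)(C)C)C(c1ccc(O[Si](C)(C)C(C)(C)C)c(OC)c1)S(=O)(=O)c1ccc(C)cc1
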